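**Plan**

Numbering follows the labdane skeleton: ring A is C1–C5 with C10, ring B is C5–C10, C17 sits on C8, C18 and C19 on C4, C20 on C10, and the side chain is C11–C16.
Retrosynthetic cuts, in order: the butenolide (C12–C13 by cross-metathesis of an allyl group, then alkene migration), the C4–C18 bond (enolate methylation), the C10–C1 bond (ring A, key step), the C4–C5 bond (β-keto ester enolate plus α-bromo ketone), and the C9–C11 bond (enolate allylation).
Forward: ring B is present from the start as a cyclohexenone ester; the C9 and C5 side chains are attached, ring A is closed by the C10–C1 bond, and the butenolide is added last.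
The key event rests on two features of ring A: C10 is a fully substituted carbon carrying a methyl group, so it can be a tertiary radical made by hydrogen-atom transfer to a C10=C20 methylene; C1 stands β to the C3 oxygen, so it can be the terminus of a vinyl ketone. The two are joined 6-endo.
Stereochemistry: C8 from the chiral copper hydride catalyst; C9 and C5 relative to C8 under thermodynamic control through the C10 ketone (all-equatorial ring B); C10 in the key step (chair-like closure to the trans-decalin, convergent for C4); C4 by methylation opposite the axial C20; C3 by axial hydride attack.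

Key step: step 6

Remark: in step 1 the (S)-bisphosphine is assumed to deliver hydride to the face of C8 that gives the (1S) ester 3; if the sense of induction is the opposite, the (R)-ligand is used.

**Route**

Step 1
Reactants: 1 methyl 3-oxocyclohex-1-ene-1-carboxylate
Product: 3 methyl (1S,2R)-3-oxo-2-(prop-2-en-1-yl)cyclohexane-1-carboxylate, via diphenylsilyl enol ether 2 (not isolated)
Conditions: CuCl (5 mol%), NaOtBu (5 mol%), (S)-p-Tol-BINAP (5 mol%), Ph2SiH2, toluene, 0 °C; then allyl bromide, Bu4N[Ph3SiF2] (TBAT), CH2Cl2, rt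
Reagents that add atoms: allyl bromide, C=CCBr
Why: Asymmetric conjugate reduction by a ligated copper hydride (Buchwald-type CuH catalysis) should put the hydride on the carbon β to the ketone and so fix C8 from the catalyst, and fluoride-triggered allylation of the regiodefined silyl enol ether at C9 should occur anti to the neighbouring ester, giving the trans keto ester.

Step 2
Reactants: 3 methyl (1S,2R)-3-oxo-2-(prop-2-en-1-yl)cyclohexane-1-carboxylate
Product: 5 methyl (1S,2R)-4-bromo-3-oxo-2-(prop-2-en-1-yl)cyclohexane-1-carboxylate (both epimers at the C–Br carbon), via trimethylsilyl enol ether 4 (not isolated)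
Conditions: LiN(iPr)2, THF, −78 °C; Me3SiCl; then NBS, THF, −78 → 0 °C
Reagents that add atoms: N-bromosuccinimide, O=C1CCC(=O)N1Br
Why: Kinetic deprotonation by the hindered amide takes the less substituted α-CH2 (C5), and bromination of the resulting silyl enol ether (α-halogenation of a ketone through its enol ether) should place the leaving group there; the C–Br centre may be a mixture because it is erased in the next step.

Step 3
Reactants: 5 methyl (1S,2R)-4-bromo-3-oxo-2-(prop-2-en-1-yl)cyclohexane-1-carboxylate; 6 methyl 5-methoxy-3-oxopentanoate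
Product: 7 methyl (1S,2R,4R)-4-(1,5-dimethoxy-1,3-dioxopentan-2-yl)-3-oxo-2-(prop-2-en-1-yl)cyclohexane-1-carboxylate (epimers at the side-chain carbon, partly enolised)
Conditions: 6, NaH, THF, 0 °C; then 5, 0 °C → rt; then DBU (cat.), MeOH, 40 °C
Reagents that add atoms: none
Why: SN2 alkylation of the stabilised β-keto ester enolate by the α-bromo ketone should build the C4–C5 bond, and base equilibration of the ketone α-centre should then move the new chain into the equatorial position cis to the C9 allyl group (thermodynamic control through the C10 ketone), while C4 remains an epimerising β-keto ester carbon.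

Step 4
Reactants: 7 methyl (1S,2R,4R)-4-(1,5-dimethoxy-1,3-dioxopentan-2-yl)-3-oxo-2-(prop-2-en-1-yl)cyclohexane-1-carboxylate
Product: 8 methyl (1S,2R,4R)-4-(1,5-dimethoxy-1,3-dioxopentan-2-yl)-3-methylidene-2-(prop-2-en-1-yl)cyclohexane-1-carboxylate
Conditions: Ph3PCH3Br, NaN(SiMe3)2, THF, 0 → 65 °C
Reagents that add atoms: methyltriphenylphosphonium bromide (as its ylide), C[P+](c1ccccc1)(c1ccccc1)c1ccccc1.[Br-]
Why: Wittig methylenation should convert the C10 ketone into the 1,1-disubstituted alkene C10=C20, with the β-keto ester shielded as its enolate so that only the ring ketone reacts; no stereocentre is formed.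

Step 5
Reactants: 8 methyl (1S,2R,4R)-4-(1,5-dimethoxy-1,3-dioxopentan-2-yl)-3-methylidene-2-(prop-2-en-1-yl)cyclohexane-1-carboxylate
Product: 9 methyl (1S,2R,4R)-4-(1-methoxy-1,3-dioxopent-4-en-2-yl)-3-methylidene-2-(prop-2-en-1-yl)cyclohexane-1-carboxylate
Conditions: LiN(iPr)2 (2.2 equiv), THF, −78 → 0 °C; AcOH, −78 °C
Reagents that add atoms: none
Why: Two equivalents of amide base should form the β-keto ester dianion, whose γ-carbanion expels the β-methoxide (E1cB elimination) and unmasks the vinyl ketone; any C8 ester enolate formed on the way is reprotonated on quench and is re-equilibrated in step 7.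

Step 6
Reactants: 9 methyl (1S,2R,4R)-4-(1-methoxy-1,3-dioxopent-4-en-2-yl)-3-methylidene-2-(prop-2-en-1-yl)cyclohexane-1-carboxylate
Product: 10 dimethyl (4aS,5R,6S,8aR)-4a-methyl-2-oxo-5-(prop-2-en-1-yl)decahydronaphthalene-1,6-dicarboxylate (epimers at C1 of the ring system, partly enolised)
Conditions: Fe(acac)3 (30 mol%), PhSiH3, EtOH/(CH2OH)2, 60 °C, 0.02 M
Reagents that add atoms: none
Why: Hydrogen-atom transfer from the iron hydride (from Fe(acac)3 and PhSiH3) to the terminal carbon C20 of the 1,1-disubstituted alkene should give the tertiary C10 radical, which adds to C1, the β-carbon of the vinyl ketone, and the stabilised radical at C2 is then reduced and protonated; the closest known reaction type is the MHAT-initiated reductive olefin coupling (radical Giese cyclisation onto an enone). Ring A closes in the 6-endo-trig mode, the 5-exo alternative being disfavoured because it would bond the nucleophilic radical to the carbon α to the carbonyl. The new stereocentre C10 is controlled by the chair of ring B, in which the C5 chain, the C9 allyl group and the C8 ester are all equatorial: closure through the equatorial lobe gives a chair–chair trans-decalin with only the small methyl group axial, as in the second ring closure of radical polyene cyclisations, whereas closure through the axial lobe would force C6 into an axial position on the new ring. The step needs hydrogen-atom transfer to the exocyclic alkene in preference to the monosubstituted allyl alkene and the electron-poor vinyl ketone, which the faster reaction of metal hydrides with 1,1-disubstituted electron-rich alkenes should secure, and 6-endo regioselectivity, which the polarisation of the enone should secure. Both C4 epimers and the enol form of the β-keto ester lead to the same product, so nothing has to be controlled at C4 before the ring is closed.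

Step 7
Reactants: 10 dimethyl (4aS,5R,6S,8aR)-4a-methyl-2-oxo-5-(prop-2-en-1-yl)decahydronaphthalene-1,6-dicarboxylate
Product: 11 dimethyl (1S,4aS,5R,6S,8aS)-1,4a-dimethyl-2-oxo-5-(prop-2-en-1-yl)decahydronaphthalene-1,6-dicarboxylate
Conditions: NaOMe, MeOH, 50 °C; then MeI, rt
Reagents that add atoms: iodomethane, CI
Why: Methoxide should first equilibrate the C8 ester to the equatorial position (its axial epimer would be syn-axial to the C10 methyl), and the β-keto ester enolate is then C-methylated (β-keto ester alkylation) from the face opposite the axial C10 methyl, as in podocarpate-type methylations, which puts the new methyl equatorial and the ester (future C19) axial at C4.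

Step 8
Reactants: 11 dimethyl (1S,4aS,5R,6S,8aS)-1,4a-dimethyl-2-oxo-5-(prop-2-en-1-yl)decahydronaphthalene-1,6-dicarboxylate
Product: 12 dimethyl (1S,2R,4aS,5R,6S,8aS)-2-hydroxy-1,4a-dimethyl-5-(prop-2-en-1-yl)decahydronaphthalene-1,6-dicarboxylate
Conditions: NaBH4, MeOH, 0 °C
Reagents that add atoms: none
Why: Borohydride should attack the C3 ketone along the axial trajectory, from the face away from the axial C4 ester, and give the equatorial 3-alcohol (hydride reduction of a hindered cyclohexanone) while the esters survive.

Step 9
Reactants: 12 dimethyl (1S,2R,4aS,5R,6S,8aS)-2-hydroxy-1,4a-dimethyl-5-(prop-2-en-1-yl)decahydronaphthalene-1,6-dicarboxylate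
Product: 13 (1R,2R,4aS,5R,6S,8aS)-1,6-bis(hydroxymethyl)-1,4a-dimethyl-5-(prop-2-en-1-yl)decahydronaphthalen-2-ol
Conditions: LiAlH4, THF, 0 → 65 °C
Reagents that add atoms: none
Why: LiAlH4 should reduce both methyl esters to the primary alcohols C17 and C19 (ester reduction); no stereocentre is formed and the terminal alkene is inert.

Step 10
Reactants: 13 (1R,2R,4aS,5R,6S,8aS)-1,6-bis(hydroxymethyl)-1,4a-dimethyl-5-(prop-2-en-1-yl)decahydronaphthalen-2-ol; 14 3-methylideneoxolan-2-one
Product: 15 (3E)-3-{2-[(1R,2S,4aS,5R,6R,8aS)-6-hydroxy-2,5-bis(hydroxymethyl)-5,8a-dimethyldecahydronaphthalen-1-yl]ethylidene}oxolan-2-one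
Conditions: 14 (excess), RuCl2(H2IMes)(=CH-C6H4-2-OiPr) (Hoveyda–Grubbs second-generation catalyst, 5 mol%), 2,6-dichloro-1,4-benzoquinone (10 mol%), CH2Cl2, 40 °C
Reagents that add atoms: none
Why: Olefin cross-metathesis of the terminal alkene with the α-methylene lactone should forge C12=C13 and give the E alkylidene lactone with loss of ethene; free hydroxyl groups are tolerated and the quinone suppresses premature alkene migration.

Step 11
Reactants: 15 (3E)-3-{2-[(1R,2S,4aS,5R,6R,8aS)-6-hydroxy-2,5-bis(hydroxymethyl)-5,8a-dimethyldecahydronaphthalen-1-yl]ethylidene}oxolan-2-one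
Product: 16 3-{2-[(1R,2S,4aS,5R,6R,8aS)-6-hydroxy-2,5-bis(hydroxymethyl)-5,8a-dimethyldecahydronaphthalen-1-yl]ethyl}furan-2(5H)-one (14-deoxy-17-hydroxyandrographolide)
Conditions: RhCl3·3H2O (10 mol%), EtOH, 80 °C
Reagents that add atoms: none
Why: Rhodium hydride mediated alkene isomerisation (Grieco-type migration of an exocyclic lactone alkene into the ring) should move the double bond from C12=C13 to C13=C14 and give the more stable endocyclic butenolide without touching any stereocentre.

**Compound list**

1 | methyl 3-oxocyclohex-1-ene-1-carboxylate | COC(=O)C1=CC(=O)CCC1 | starting material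
2 | methyl (1S)-3-[(diphenylsilyl)oxy]cyclohex-2-ene-1-carboxylate | COC(=O)[C@H]1CCCC(O[SiH](c2ccccc2)c2ccccc2)=C1 | intermediate (not isolated)
3 | methyl (1S,2R)-3-oxo-2-(prop-2-en-1-yl)cyclohexane-1-carboxylate | O=C1CCC[C@H](C(=O)OC)[C@H]1CC=C | intermediate
4 | methyl (1S,2R)-2-(prop-2-en-1-yl)-3-[(trimethylsilyl)oxy]cyclohex-3-ene-1-carboxylate | C[Si](C)(C)OC1=CCC[C@H](C(=O)OC)[C@H]1CC=C | intermediate (not isolated)
5 | methyl (1S,2R)-4-bromo-3-oxo-2-(prop-2-en-1-yl)cyclohexane-1-carboxylate (both C4 epimers) | BrC1CC[C@H](C(=O)OC)[C@@H](CC=C)C1=O | intermediate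
6 | methyl 5-methoxy-3-oxopentanoate | COCCC(=O)CC(=O)OC | starting material
7 | methyl (1S,2R,4R)-4-(1,5-dimethoxy-1,3-dioxopentan-2-yl)-3-oxo-2-(prop-2-en-1-yl)cyclohexane-1-carboxylate (side-chain carbon epimeric) | COCCC(=O)C(C(=O)OC)[C@H]1CC[C@H](C(=O)OC)[C@@H](CC=C)C1=O | intermediate
8 | methyl (1S,2R,4R)-4-(1,5-dimethoxy-1,3-dioxopentan-2-yl)-3-methylidene-2-(prop-2-en-1-yl)cyclohexane-1-carboxylate (side-chain carbon epimeric) | COCCC(=O)C(C(=O)OC)[C@H]1CC[C@H](C(=O)OC)[C@@H](CC=C)C1=C | intermediate
9 | methyl (1S,2R,4R)-4-(1-methoxy-1,3-dioxopent-4-en-2-yl)-3-methylidene-2-(prop-2-en-1-yl)cyclohexane-1-carboxylate (side-chain carbon epimeric) | C=CC(=O)C(C(=O)OC)[C@H]1CC[C@H](C(=O)OC)[C@@H](CC=C)C1=C | intermediate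
10 | dimethyl (4aS,5R,6S,8aR)-4a-methyl-2-oxo-5-(prop-2-en-1-yl)decahydronaphthalene-1,6-dicarboxylate (C1 epimeric) | COC(=O)C1[C@H]2CC[C@H](C(=O)OC)[C@@H](CC=C)[C@]2(C)CCC1=O | intermediate
11 | dimethyl (1S,4aS,5R,6S,8aS)-1,4a-dimethyl-2-oxo-5-(prop-2-en-1-yl)decahydronaphthalene-1,6-dicarboxylate | C[C@]1(C(=O)OC)[C@H]2CC[C@H](C(=O)OC)[C@@H](CC=C)[C@]2(C)CCC1=O | intermediate
12 | dimethyl (1S,2R,4aS,5R,6S,8aS)-2-hydroxy-1,4a-dimethyl-5-(prop-2-en-1-yl)decahydronaphthalene-1,6-dicarboxylate | C[C@]1(C(=O)OC)[C@H]2CC[C@H](C(=O)OC)[C@@H](CC=C)[C@]2(C)CC[C@H]1O | intermediate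
13 | (1R,2R,4aS,5R,6S,8aS)-1,6-bis(hydroxymethyl)-1,4a-dimethyl-5-(prop-2-en-1-yl)decahydronaphthalen-2-ol | C[C@]1(CO)[C@H]2CC[C@H](CO)[C@@H](CC=C)[C@]2(C)CC[C@H]1O | intermediate
14 | 3-methylideneoxolan-2-one (α-methylene-γ-butyrolactone) | C=C1CCOC1=O | starting material
15 | (3E)-3-{2-[(1R,2S,4aS,5R,6R,8aS)-6-hydroxy-2,5-bis(hydroxymethyl)-5,8a-dimethyldecahydronaphthalen-1-yl]ethylidene}oxolan-2-one | C[C@]1(CO)[C@H]2CC[C@H](CO)[C@@H](C/C=C3\CCOC3=O)[C@]2(C)CC[C@H]1O | intermediate
16 | 3-{2-[(1R,2S,4aS,5R,6R,8aS)-6-hydroxy-2,5-bis(hydroxymethyl)-5,8a-dimethyldecahydronaphthalen-1-yl]ethyl}furan-2(5H)-one (14-deoxy-17-hydroxyandrographolide) | C[C@]1(CO)[C@H]2CC[C@H](CO)[C@@H](CCC3=CCOC3=O)[C@]2(C)CC[C@H]1O | target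

**Step count and risks**

Total step count: 11. Longest linear sequence: 11 steps (1 → 16).

Steps most likely to fail:

Step 6 (key step). Hydrogen-atom transfer to the monosubstituted allyl alkene, or plain reduction of the vinyl ketone, may compete with cyclisation, and part of the material may close through the axial lobe to the cis ring fusion. The fallback sets out from 9 and returns at 10. HBr in AcOH/CH2Cl2 at −20 °C should add to the exocyclic alkene (Markovnikov) and to the vinyl ketone (conjugate addition) and give methyl (1S,2R,4R)-3-bromo-4-(5-bromo-1-methoxy-1,3-dioxopentan-2-yl)-3-methyl-2-(prop-2-en-1-yl)cyclohexane-1-carboxylate F1. Et3N in CH2Cl2 at 0 °C should take HBr off the β-bromo ketone again and give methyl (1S,2R,4R)-3-bromo-4-(1-methoxy-1,3-dioxopent-4-en-2-yl)-3-methyl-2-(prop-2-en-1-yl)cyclohexane-1-carboxylate F2. Bu3SnH and AIBN (benzene, 80 °C, slow addition) should then abstract the tertiary bromine, and the same C10 radical closes to 10 (tin hydride radical cyclisation) with no metal hydride present that could touch the allyl group.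

Step 3. The enolate may attack the ketone carbonyl and then close to a dihydrofuran (Feist–Benary pathway), or HBr may be eliminated instead of substituted. The fallback sets out from 3 (with 6) and returns at 7. The kinetic lithium enolate of 3 (LiN(iPr)2, THF, −78 °C) is silylated with TBSOTf to the isolable methyl (1S,2R)-3-{[tert-butyl(dimethyl)silyl]oxy}-2-(prop-2-en-1-yl)cyclohex-3-ene-1-carboxylate F3. This is coupled oxidatively with 6 using (NH4)2Ce(NO3)6 and NaHCO3 in MeCN at −20 °C: the β-keto ester radical adds to the electron-rich enol ether, the adduct radical is oxidised by tetravalent cerium and loses the silyl group, and 7 results after the same base equilibration.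

Step 1. Enantioselectivity may be low with the ester-substituted enone, or hydride may be delivered β to the ester instead of β to the ketone. The fallback sets out from 1 and returns at 3. The same tandem reduction–allylation run with achiral [(Ph3P)CuH]6 and Ph2SiH2, then allyl bromide and TBAT, should give the racemic trans keto ester, that is 3 together with its mirror image methyl (1R,2S)-3-oxo-2-(prop-2-en-1-yl)cyclohexane-1-carboxylate F4. The enantiomers are separated by preparative chromatography on a chiral stationary phase.

Further compounds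
F1 | step 6 | methyl (1S,2R,4R)-3-bromo-4-(5-bromo-1-methoxy-1,3-dioxopentan-2-yl)-3-methyl-2-(prop-2-en-1-yl)cyclohexane-1-carboxylate (epimeric at C3 and at the side-chain carbon) | BrCCC(=O)C(C(=O)OC)[C@H]1CC[C@H](C(=O)OC)[C@@H](CC=C)C1(C)Br
F2 | step 6 | methyl (1S,2R,4R)-3-bromo-4-(1-methoxy-1,3-dioxopent-4-en-2-yl)-3-methyl-2-(prop-2-en-1-yl)cyclohexane-1-carboxylate (epimeric at C3 and at the side-chain carbon) | C=CC(=O)C(C(=O)OC)[C@H]1CC[C@H](C(=O)OC)[C@@H](CC=C)C1(C)Br
F3 | step 3 | methyl (1S,2R)-3-{[tert-butyl(dimethyl)silyl]oxy}-2-(prop-2-en-1-yl)cyclohex-3-ene-1-carboxylate | CC(C)(C)[Si](C)(C)OC1=CCC[C@H](C(=O)OC)[C@H]1CC=C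
F4 | step 1 | methyl (1R,2S)-3-oxo-2-(prop-2-en-1-yl)cyclohexane-1-carboxylate | O=C1CCC[C@@H](C(=O)OC)[C@@H]1CC=C
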